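**Strategy.** Tauranin's quinone ring (C-1 and C-4 carbonyls, C-2 OH, C-3 bearing C-11 of the drimane, C-5 H, C-6 CH2OH) is read as an oxidised 5-substituted resorcinol: the oxygens at C-2 and C-4 flank C-3, and C-6 carries one carbon. Such a ring is the aldol fold of a 1,3,5-tricarbonyl chain. The chain is grown on the side chain of (+)-manool after its cleavage to a methyl ketone: oxalate is added at the methyl group, acetate at C-12 of the labdane. The key step closes the benzene ring of the acyclic 2,4,6-trioxoheptanoate by aldol cycloaromatisation, forming the C-5–C-6 bond. Ester reduction and oxygenation at C-1 finish; all stereocentres come from manool.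

Key step: step 4

Remark: (+)-manool is taken as a commercial chiral-pool terpene with the 5S,9S,10S decalin of the target; the two free ring CH positions of resorcinol 9 are constitutionally equivalent (local mirror plane through the two substituted carbons), so step 6 can give only one quinone constitution.

Abbreviation: Dr = (1S,4aS,8aS)-5,5,8a-trimethyl-2-methylidenedecahydronaphthalen-1-yl, the drim-8(12)-ene decalin joined through C-9 (5α-H, 9α-H, 10β-CH3).

Step 1
Reactants: 1 (+)-manool, (13R)-labda-8(17),14-dien-13-ol
Product: 2 14,15-dinorlabd-8(17)-en-13-one (Dr–CH2CH2–CO–CH3)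
Conditions: KMnO4, MgSO4, acetone, 0 °C → rt
Reagents that add atoms: none
Why: Permanganate oxidative degradation of the tertiary vinyl carbinol (hydroxylation of the unhindered C-14/C-15 alkene, then C-13/C-14 cleavage) should leave C-13 as the ketone, while the hindered 1,1-disubstituted C-8(17) alkene reacts much more slowly under cold buffered conditions; C-5, C-9 and C-10 are untouched.

Step 2
Reactants: 2 14,15-dinorlabd-8(17)-en-13-one; 3 dimethyl oxalate
Product: 4 methyl 2,4-dioxo-6-Dr-hexanoate (enolised 2,4-diketo ester)
Conditions: LiN(SiMe3)2, THF, −78 °C; then 3 (2 equiv), −78 °C → rt; 1 M HCl work-up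
Reagents that add atoms: none
Why: Crossed Claisen condensation: the kinetic lithium enolate forms at the methyl group (C-16) and is acylated by the non-enolisable oxalate, and the product should stay protected as its chelated enolate until work-up.

Step 3
Reactants: 4 methyl 2,4-dioxo-6-Dr-hexanoate; 5 N-methoxy-N-methylacetamide
Product: 6 methyl 2,4,6-trioxo-5-(Dr-methyl)heptanoate (mixture of C-5 epimers and enol tautomers, used crude)
Conditions: LiN(i-Pr)2 (2.3 equiv), THF, −78 → −20 °C; then 5, −78 → 0 °C; AcOH, −78 °C
Reagents that add atoms: none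
Why: Terminal acylation of a 1,3-dicarbonyl dianion (Weinreb ketone synthesis): after the enolic proton the only α-hydrogens left are at C-5 (C-12 of the labdane), the carbanion there is the most nucleophilic site, and the chelated amide adduct should release the acetyl ketone only on quench; the new C-5 centre is a labile α-carbon that later becomes an arene carbon.

Step 4
Reactants: 6 methyl 2,4,6-trioxo-5-(Dr-methyl)heptanoate
Product: 8 methyl 3,5-dihydroxy-4-(Dr-methyl)benzoate, via cyclic aldol adduct 7 (not isolated)
Conditions: K2CO3, MeOH, 0 °C → rt; aq. NaH2PO4 work-up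
Reagents that add atoms: none
Why: Carbonate generates the enolate of the acetyl group, whose terminal carbon (C-7) adds to the α-keto ester carbonyl C-2 to give aldol 7, which loses water by E1cB elimination and enolises twice to benzoate 8. The closest known reaction type is the biomimetic (polyketide-type) aldol cycloaromatisation of 1,3,5-tricarbonyl chains to resorcinols. The one ring formed is the benzene ring, closed in the 6-(enolendo)-exo-trig mode by the C-7/C-2 bond, which becomes the bond between the ring CH (quinone C-5) and the carbon that carries CH2OH (quinone C-6). No stereocentre is created, and the labile centres of 6 and 7 are erased on aromatisation. The step needs C- over O-cyclisation and a single aldol regiochemistry: the ester terminus has no α-hydrogen, so the acetyl methyl is the only carbon that can reach a carbonyl through a six-membered ring, the α-keto ester carbonyl is the most electrophilic one, and the basic medium disfavours the acid-promoted O-cyclisation to a γ-pyranone.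

Step 5
Reactants: 8 methyl 3,5-dihydroxy-4-(Dr-methyl)benzoate
Product: 9 5-(hydroxymethyl)-2-(Dr-methyl)benzene-1,3-diol
Conditions: LiAlH4 (excess), THF, 0 °C → reflux; aq. KNaC4H4O6 work-up (no strong acid)
Reagents that add atoms: none
Why: Hydride reduction of the benzoate ester to the benzylic alcohol should proceed with the phenols merely deprotonated; the meta relationship of OH and CH2OH excludes quinone-methide over-reduction and the isolated alkene is inert.

Step 6
Reactants: 9 5-(hydroxymethyl)-2-(Dr-methyl)benzene-1,3-diol
Product: 10 tauranin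
Conditions: K2NO(SO3)2 (Fremy's salt), KH2PO4, acetone–H2O, 0 °C → rt
Reagents that add atoms: potassium nitrosodisulfonate (Fremy's salt), [K+].[K+].[O]N(S(=O)(=O)[O-])S(=O)(=O)[O-]
Why: Teuber oxidation: the phenoxyl radical should be trapped by a second nitroxide at a free carbon para to a hydroxyl (the position between the hydroxyls is blocked), and loss of imidodisulfonate gives the para-quinone whose remaining hydroxyl is the C-2 OH; alkene and benzylic alcohol are inert.

**Compound list**
1 | (+)-manool, (13R)-labda-8(17),14-dien-13-ol | C=C1CC[C@H]2C(C)(C)CCC[C@]2(C)[C@H]1CC[C@@](C)(O)C=C | starting material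
2 | 14,15-dinorlabd-8(17)-en-13-one, 4-[(1S,4aS,8aS)-5,5,8a-trimethyl-2-methylidenedecahydronaphthalen-1-yl]butan-2-one | C=C1CC[C@H]2C(C)(C)CCC[C@]2(C)[C@H]1CCC(C)=O | intermediate
3 | dimethyl oxalate | COC(=O)C(=O)OC | starting material
4 | methyl 2,4-dioxo-6-[(1S,4aS,8aS)-5,5,8a-trimethyl-2-methylidenedecahydronaphthalen-1-yl]hexanoate | C=C1CC[C@H]2C(C)(C)CCC[C@]2(C)[C@H]1CCC(=O)CC(=O)C(=O)OC | intermediate
5 | N-methoxy-N-methylacetamide | CON(C)C(C)=O | starting material
6 | methyl 2,4,6-trioxo-5-{[(1S,4aS,8aS)-5,5,8a-trimethyl-2-methylidenedecahydronaphthalen-1-yl]methyl}heptanoate (C-5 unassigned, labile) | C=C1CC[C@H]2C(C)(C)CCC[C@]2(C)[C@H]1CC(C(C)=O)C(=O)CC(=O)C(=O)OC | intermediate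
7 | methyl 1-hydroxy-3,5-dioxo-4-{[(1S,4aS,8aS)-5,5,8a-trimethyl-2-methylidenedecahydronaphthalen-1-yl]methyl}cyclohexane-1-carboxylate (cyclic aldol, ring centres unassigned, not isolated) | C=C1CC[C@H]2C(C)(C)CCC[C@]2(C)[C@H]1CC1C(=O)CC(O)(C(=O)OC)CC1=O | intermediate
8 | methyl 3,5-dihydroxy-4-{[(1S,4aS,8aS)-5,5,8a-trimethyl-2-methylidenedecahydronaphthalen-1-yl]methyl}benzoate | C=C1CC[C@H]2C(C)(C)CCC[C@]2(C)[C@H]1Cc1c(O)cc(C(=O)OC)cc1O | intermediate
9 | 5-(hydroxymethyl)-2-{[(1S,4aS,8aS)-5,5,8a-trimethyl-2-methylidenedecahydronaphthalen-1-yl]methyl}benzene-1,3-diol | C=C1CC[C@H]2C(C)(C)CCC[C@]2(C)[C@H]1Cc1c(O)cc(CO)cc1O | intermediate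
10 | tauranin, 2-hydroxy-6-(hydroxymethyl)-3-{[(1S,4aS,8aS)-5,5,8a-trimethyl-2-methylidenedecahydronaphthalen-1-yl]methyl}cyclohexa-2,5-diene-1,4-dione | C=C1CC[C@H]2C(C)(C)CCC[C@]2(C)[C@H]1CC1=C(O)C(=O)C(CO)=CC1=O | target

**Step count.** Total: 6 steps. Longest linear sequence: 6 steps (1 → 10).

**Steps most likely to fail**

Step 4 (key step). Retro-Claisen loss of the acetyl group by methoxide, or five-membered Dieckmann closure of C-5 onto the ester, may compete with the aldol. The fallback sets out from 6 and changes the order of events. Mild acid (pyridinium p-toluenesulfonate, toluene, 60 °C, 4 Å sieves) should cyclodehydrate the 1,5-dicarbonyl unit to the γ-pyranone methyl 6-methyl-4-oxo-5-(Dr-methyl)-4H-pyran-2-carboxylate F1, which locks the chain against both side reactions. F1 is then treated with NaOMe in MeOH at 50 °C (AcOH work-up): methoxide adds at C-2 of the pyranone, the ring opens, and the methyl carbon recloses on the same carbon with loss of methoxide (pyranone-to-phenol ring transformation). The same ring bond is formed and the route is rejoined at 8.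

Step 3. Slow acyl transfer may let the dianion be quenched by proton exchange or attack its own ester. The fallback sets out from 4 and replaces acylation by aldol addition and oxidation. The same dianion is trapped at −78 °C with acetaldehyde, a much faster electrophile, to give the hydroxy diketo ester methyl 5-(1-hydroxyethyl)-2,4-dioxo-6-Dr-hexanoate F2. Oxidation of the secondary alcohol with Dess–Martin periodinane (NaHCO3, CH2Cl2, 0 °C) returns to 6.

Step 6. Over-oxidation or radical coupling of the electron-rich resorcinol may occur instead of clean para-oxygenation. The fallback sets out from 9 and introduces the oxygen in two-electron steps. Ortho-formylation (MgCl2, Et3N, paraformaldehyde, MeCN, reflux) should give 2,4-dihydroxy-6-(hydroxymethyl)-3-(Dr-methyl)benzaldehyde F3. Dakin oxidation (H2O2, NaOH, THF–H2O, 0 °C) converts it to 6-(hydroxymethyl)-3-(Dr-methyl)benzene-1,2,4-triol F4. After excess peroxide is destroyed with Na2SO3, F4 is autoxidised by air in the basic solution to 10.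

**Further compounds**
F1 | step 4 | methyl 6-methyl-4-oxo-5-{[(1S,4aS,8aS)-5,5,8a-trimethyl-2-methylidenedecahydronaphthalen-1-yl]methyl}-4H-pyran-2-carboxylate | C=C1CC[C@H]2C(C)(C)CCC[C@]2(C)[C@H]1CC1=C(C)OC(C(=O)OC)=CC1=O
F2 | step 3 | methyl 5-(1-hydroxyethyl)-2,4-dioxo-6-[(1S,4aS,8aS)-5,5,8a-trimethyl-2-methylidenedecahydronaphthalen-1-yl]hexanoate | C=C1CC[C@H]2C(C)(C)CCC[C@]2(C)[C@H]1CC(C(C)O)C(=O)CC(=O)C(=O)OC
F3 | step 6 | 2,4-dihydroxy-6-(hydroxymethyl)-3-{[(1S,4aS,8aS)-5,5,8a-trimethyl-2-methylidenedecahydronaphthalen-1-yl]methyl}benzaldehyde | C=C1CC[C@H]2C(C)(C)CCC[C@]2(C)[C@H]1Cc1c(O)cc(CO)c(C=O)c1O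
F4 | step 6 | 6-(hydroxymethyl)-3-{[(1S,4aS,8aS)-5,5,8a-trimethyl-2-methylidenedecahydronaphthalen-1-yl]methyl}benzene-1,2,4-triol | C=C1CC[C@H]2C(C)(C)CCC[C@]2(C)[C@H]1Cc1c(O)cc(CO)c(O)c1O
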